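## Analysis of the target

Target 17 (C26H36O5) is an acyclic pentan-3-one (chain C-1 to C-5). C-2 carries ring B, a 6-ethyl-3,5-dimethyl-4-oxo-4H-pyran-2-yl group, and C-4 carries ring A, a 3,5-dimethyl-4-oxo-6-pentyl-4H-pyran-2-yl group. The two fully substituted γ-pyranones are neither fused nor bridged.

The only stereocentres are C-2 and C-4, both S. Each bears H, a methyl group, the C-3 carbonyl carbon and the sp2 carbon C-2 of a pyranone. The two centres therefore have the same local environment and are homochiral about C-3 (pseudo-C2 symmetry, broken only by ethyl versus pentyl at C-6 of the rings). The heterochiral arrangement is the meso-like diastereomer.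

Both stereogenic C–H bonds are activated twice, by the ketone and by the vinylogous-ester position of a pyranone. They epimerise with amines, alkoxides, strong acid or long contact with silica, and no other stereo-element exists that could relay or restore configuration across the sp2 carbon C-3.

The rings are vinylogous esters. Hard nucleophiles open them at C-2/C-6, the CH2 groups of the ethyl and pentyl substituents are vinylogously acidic, and the ring carbonyls are hindered and poorly electrophilic.

The synthesis is hard for one reason: two labile tertiary α-carbonyl centres must be set in absolute terms, late, under almost neutral conditions, on two halves that are nearly but not quite identical.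

The feature the route uses is the pair of C(sp3)–C(sp2) bonds chain C-2–ring B C-2 and chain C-4–ring A C-2. Read this way, 17 is pentan-3-one heteroarylated at both α-carbons, and each bond can be made stereoconvergently from a planar α-keto radical at C-2 or C-4.

## Retrosynthetic reasoning

**17 to 15 and 16.** The bond chain C-2–ring B C-2 is cut. This gives bromo ketone 15, which holds ring A and the C-4 centre and carries bromine at C-2 as a mixture of epimers, and the ring B zinc reagent 16. The cut is made at the stereocentre itself: a chiral nickel catalyst can convert both C-2 epimers of 15, through one planar α-keto radical, into one configuration. The forward step must set C-2 under catalyst control and must leave the acidic C-4–H untouched. It is the last step, so nothing afterwards can scramble either centre.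

**15 to 13 and 14.** The same cut is made at chain C-4–ring A C-2, leading to 2,4-dibromopentan-3-one 13 and the ring A zinc reagent 14. The dibromide is chosen because both leaving groups are in place before any labile centre exists. A bromination after the first coupling would go to the doubly activated C-4–H, not to C-2. The meso/racemic composition of 13 is irrelevant in a radical coupling. The forward step needs mono-coupling (excess 13) and catalyst control at C-4.

**14 and 16 to 10 and 12.** The C–Zn bonds are traced back to the C–I bonds of iodopyranones 10 and 12 by zinc insertion. A neutral insertion is used because any base would attack the lateral CH2 groups of the pentyl and ethyl substituents instead of the ring position.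

**10 and 12 to 8 with 9 or 11.** The ring C-6–alkyl bonds are cut. Both rings come from one symmetrical building block, 2,6-diiodo-3,5-dimethyl-4H-pyran-4-one 8, and differ only in the alkylzinc partner (pentylzinc bromide 9 or diethylzinc 11). This turns the near-identity of the two halves into an advantage.

**8 to 6 to 4.** The two C–I bonds are traced back to the two ring C–H bonds of 3,5-dimethyl-4H-pyran-4-one 4, by way of mono-iodide 6, through directed C–H zincation and iodination. This is clean at this stage because C-3/C-5 are blocked by methyl groups and no lateral acidic CH2 is present yet.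

**4 to 1 and 2.** The ring is opened at O-1 and at the C-2/C-3 and C-5/C-6 bonds: pentan-3-one 1 supplies C-3, C-4, C-5 and both methyl groups, and the aminal ester 2 supplies C-2 and C-6. Since 13 is the α,α'-dibromide of 1, the whole carbon skeleton of 17 apart from the two alkyl groups and four one-carbon units derives from three pentan-3-one units.

## Alternatives that were turned down

**Alternative 1:** the textbook polypropionate route.
- Disconnection: both pyranones are opened to 1,3,5-triketone arms, C-3 is carried as a protected carbinol, and the C-2/C-3/C-4 stereotriad comes from auxiliary-controlled propionate aldol reactions.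
- Forward key step: cyclodehydration of each triketone arm to its ring, deprotection to the bis-pyranone carbinol A1, and Dess–Martin oxidation of A1 to 17.
- Reason for rejection: each ring costs an aldol or acylation with a β-diketone dianion, an oxidation and a cyclodehydration, and this must be done twice on ends that have to be told apart by protecting groups. C-3 costs a protection, a deprotection and an oxidation. The result is well over a dozen linear steps. The dianion steps act on β-silyloxy carbonyl compounds that can eliminate or epimerise, so the stereochemical information is carried through the longest and harshest part of the route.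

**Alternative 2:** vinylogous aldol at the carbinol level.
- Disconnection: the C-3–C-2 bond.
- Forward key step: the lateral lithium dienolate of the symmetrical pyranone A2 adds to aldehyde A3; oxidation of the adduct A1 gives 17.
- Reason for rejection: the aldol creates C-2 with no controlling element. Felkin control by the C-4 centre of A3 addresses C-3, which the oxidation destroys, not C-2. A3 is an α-pyranyl aldehyde and is configurationally fragile towards the basic dienolate. Making A3 by lateral chemistry fails on structure, because its ring A precursor has two equally acidic lateral CH2 groups (ethyl and pentyl). The route is short but stereorandom at C-2.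

**Alternative 3:** reductive acyl cross-coupling at the ketone level.
- Disconnection: the C-3–C-2 bond.
- Forward key step: enantioconvergent nickel-catalysed reductive coupling of acid chloride A4 with the racemic lateral chloride A5.
- Reason for rejection: only C-2 is set by the catalyst. C-4 has to be built into A4 by a separate asymmetric sequence of four to five steps. A4 has an α-H that is also the vinylogous α-H of ring A, so it would lose HCl to the ketene and racemise. α-Branched acid chlorides give hindered acyl-nickel species that couple slowly and decarbonylate. The partners together need more steps than the chosen route needs in total.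

Key step: step 7

Remark on the chemistry: the sense of induction of a nickel–pybox catalyst with a 4-oxopyran-2-ylzinc nucleophile cannot be taken over from the aryl series. The ligand antipode that gives the S centre is therefore assigned once on 15 (both antipodes are available) and used unchanged in step 7. Compound 13 is used as the commercial mixture of meso and racemic forms.

## Route

Step 1
Reactants: 1 pentan-3-one; 2 tert-butoxybis(dimethylamino)methane
Product: 4 3,5-dimethyl-4H-pyran-4-one, via bis-enaminone 3 (not isolated)
Conditions: 2 (2.5 equiv), neat, 110–130 °C, volatiles distilled off; then 2 M aq. HCl, 60 °C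
Reagents that add atoms: tert-butoxybis(dimethylamino)methane (2), CN(C)C(OC(C)(C)C)N(C)C; water, O
Why: Aminomethylenation of both α-CH2 groups of the ketone gives the cross-conjugated bis-enaminone; aqueous acid hydrolyses one vinylogous amide to the hydroxymethylene ketone, whose oxygen adds to the other enaminone carbon and expels dimethylamine to close the pyranone (condensation and cyclodehydration, no stereocentre).

Step 2
Reactants: 4 3,5-dimethyl-4H-pyran-4-one
Product: 6 2-iodo-3,5-dimethyl-4H-pyran-4-one, via pyranylzinc chloride 5 (not isolated)
Conditions: TMPZnCl·LiCl (1.3 equiv), THF, 25 °C; then I2 (1.4 equiv), THF, 0 °C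
Reagents that add atoms: iodine, II
Why: Directed C–H zincation with a hindered zinc amide, a reaction type known for chromones and 4-pyranones at the carbon next to the ring oxygen; C-3 and C-5 are blocked and the ring methyl groups are not vinylogously acidic, so C-2–H is the only site, and iodinolysis of the C–Zn bond gives the iodide.

Step 3
Reactants: 6 2-iodo-3,5-dimethyl-4H-pyran-4-one
Product: 8 2,6-diiodo-3,5-dimethyl-4H-pyran-4-one, via iodopyranylzinc chloride 7 (not isolated)
Conditions: TMPZnCl·LiCl (1.3 equiv), THF, 25 °C; then I2 (1.4 equiv), THF, 0 °C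
Reagents that add atoms: iodine, II
Why: The same C–H zincation at the remaining ring position C-6, which the iodine substituent makes more acidic; a zinc amide deprotonates without iodine–metal exchange, and iodinolysis gives the symmetrical diiodide.

Step 4
Reactants: 8 2,6-diiodo-3,5-dimethyl-4H-pyran-4-one; 9 pentylzinc bromide
Product: 10 2-iodo-3,5-dimethyl-6-pentyl-4H-pyran-4-one
Conditions: 8 (2.5 equiv), 9 (0.5 M in THF, 1.0 equiv), PdCl2(dppf) (3 mol %), THF, 0 °C to rt; excess 8 recovered
Reagents that add atoms: pentylzinc bromide (9), CCCCC[Zn]Br
Why: Negishi sp2–sp3 coupling of a vinylogous acyl iodide, with a dppf ligand that keeps β-hydride elimination low; mono-coupling is enforced by the excess of 8 and helped by the slower oxidative addition of the more electron-rich product to zerovalent palladium.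

Step 5
Reactants: 8 2,6-diiodo-3,5-dimethyl-4H-pyran-4-one; 11 diethylzinc
Product: 12 2-ethyl-6-iodo-3,5-dimethyl-4H-pyran-4-one
Conditions: 8 (2.5 equiv), 11 (1.0 M in hexanes, 0.5 equiv), PdCl2(dppf) (3 mol %), THF, 0 °C to rt; excess 8 recovered
Reagents that add atoms: diethylzinc (11), CC[Zn]CC
Why: The same Negishi mono-coupling as in step 4 with an ethyl donor; the two ring halves of the target thus differ only in this reagent.

Step 6
Reactants: 10 2-iodo-3,5-dimethyl-6-pentyl-4H-pyran-4-one; 13 2,4-dibromopentan-3-one
Product: 15 (2RS,4S)-2-bromo-4-(3,5-dimethyl-4-oxo-6-pentyl-4H-pyran-2-yl)pentan-3-one, via pyranylzinc iodide 14 (not isolated)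
Conditions: Zn dust (activated), LiCl, THF, 25 °C, solution decanted from excess zinc; added slowly to 13 (3 equiv), NiCl2(dme) (8 mol %), chiral pybox ligand (e.g. Ph-pybox, 10 mol %), 1,2-dimethoxyethane/THF, −30 °C; pH 7 buffer quench at −30 °C
Reagents that add atoms: none
Why: Proposed new method: the closest known reaction type is the nickel/pybox-catalysed enantioconvergent Negishi arylation of racemic secondary α-bromo ketones with arylzinc iodides, extended here to a 4-oxopyran-2-ylzinc nucleophile and to the mono-coupling of an α,α'-dibromo ketone; bromine abstraction by the nickel–pyranyl species from either C–Br of any stereoisomer of 13 gives the same kind of planar α-keto radical (the second bromine is 1,3 to the radical and is not lost by β-scission), and its capture on the chiral nickel complex followed by reductive elimination should set C-4 as S; the excess of 13 keeps the second C–Br of 15 from reacting, and the configuration at C-2 is irrelevant because step 7 erases it.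

Step 7
Reactants: 12 2-ethyl-6-iodo-3,5-dimethyl-4H-pyran-4-one; 15 (2RS,4S)-2-bromo-4-(3,5-dimethyl-4-oxo-6-pentyl-4H-pyran-2-yl)pentan-3-one
Product: 17 (2S,4S)-2-(6-ethyl-3,5-dimethyl-4-oxo-4H-pyran-2-yl)-4-(3,5-dimethyl-4-oxo-6-pentyl-4H-pyran-2-yl)pentan-3-one, via pyranylzinc iodide 16 (not isolated)
Conditions: Zn dust (activated), LiCl, THF, 25 °C, solution decanted from excess zinc; 16 (1.5 equiv) added slowly to 15, NiCl2(dme) (10 mol %), the pybox antipode of step 6 (13 mol %), 1,2-dimethoxyethane/THF, −30 °C; pH 7 buffer quench at −30 °C; rapid chromatography on buffered silica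
Reagents that add atoms: none
Why: Proposed new method: the closest known reaction type is the nickel/pybox-catalysed enantioconvergent Negishi arylation of racemic secondary α-bromo ketones with arylzinc iodides, extended here to a 4-oxopyran-2-ylzinc nucleophile and to a bromo ketone that already carries an acidic α'-stereocentre. Transmetalation of 16 to monovalent nickel gives a nickel–pyranyl species that abstracts bromine from either C-2 epimer of 15; the planar α-keto radical at C-2 is captured by the chiral divalent nickel(pyranyl) bromide, and reductive elimination from trivalent nickel forms the C-2–ring B bond and returns monovalent nickel. No ring is closed. The new stereocentre C-2 is controlled by the ligand alone, because the radical has lost the configuration of the bromide; it is the same MeCH(radical)–C(=O)R unit meeting the same kind of nucleophile as in step 6, so the antipode that gave 4S there should give 2S here. The step needs catalyst control over any 1,3-bias from C-4, survival of the acidic C-4–H, and chemoselectivity for C–Br. The first is secured by the sp2 carbon C-3 that separates C-4 from the nickel-bound radical centre, the second by the low basicity of an sp2 organozinc at −30 °C and the buffered quench, and the third by the inertness of the hindered vinylogous-ester carbonyls of both rings towards organozinc reagents. Because both centres are set by the same catalyst, its errors should end up mainly in the meso-like (2R,4S)/(2S,4R) diastereomers, which can be removed from 17 on achiral silica, so the enantiomeric purity of 17 should be higher than that of either single coupling.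

## Compound list

1 | pentan-3-one | CCC(=O)CC | starting material
2 | tert-butoxybis(dimethylamino)methane | CN(C)C(OC(C)(C)C)N(C)C | starting material
3 | (1E,4E)-1,5-bis(dimethylamino)-2,4-dimethylpenta-1,4-dien-3-one | CN(C)/C=C(\C)C(=O)C(/C)=C/N(C)C | intermediate
4 | 3,5-dimethyl-4H-pyran-4-one | Cc1cocc(C)c1=O | intermediate
5 | (3,5-dimethyl-4-oxo-4H-pyran-2-yl)zinc chloride | Cc1coc([Zn]Cl)c(C)c1=O | intermediate
6 | 2-iodo-3,5-dimethyl-4H-pyran-4-one | Cc1coc(I)c(C)c1=O | intermediate
7 | (6-iodo-3,5-dimethyl-4-oxo-4H-pyran-2-yl)zinc chloride | Cc1c(I)oc([Zn]Cl)c(C)c1=O | intermediate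
8 | 2,6-diiodo-3,5-dimethyl-4H-pyran-4-one | Cc1c(I)oc(I)c(C)c1=O | intermediate
9 | pentylzinc bromide | CCCCC[Zn]Br | starting material
10 | 2-iodo-3,5-dimethyl-6-pentyl-4H-pyran-4-one | CCCCCc1oc(I)c(C)c(=O)c1C | intermediate
11 | diethylzinc | CC[Zn]CC | starting material
12 | 2-ethyl-6-iodo-3,5-dimethyl-4H-pyran-4-one | CCc1oc(I)c(C)c(=O)c1C | intermediate
13 | 2,4-dibromopentan-3-one (meso and racemic forms) | CC(Br)C(=O)C(C)Br | starting material
14 | (3,5-dimethyl-4-oxo-6-pentyl-4H-pyran-2-yl)zinc iodide | CCCCCc1oc([Zn]I)c(C)c(=O)c1C | intermediate
15 | (2RS,4S)-2-bromo-4-(3,5-dimethyl-4-oxo-6-pentyl-4H-pyran-2-yl)pentan-3-one | CCCCCc1oc([C@H](C)C(=O)C(C)Br)c(C)c(=O)c1C | intermediate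
16 | (6-ethyl-3,5-dimethyl-4-oxo-4H-pyran-2-yl)zinc iodide | CCc1oc([Zn]I)c(C)c(=O)c1C | intermediate
17 | (2S,4S)-2-(6-ethyl-3,5-dimethyl-4-oxo-4H-pyran-2-yl)-4-(3,5-dimethyl-4-oxo-6-pentyl-4H-pyran-2-yl)pentan-3-one | CCCCCc1oc([C@H](C)C(=O)[C@@H](C)c2oc(CC)c(C)c(=O)c2C)c(C)c(=O)c1C | target

## Step count and least certain steps

Total step count: 7. Longest linear sequence: 6 (steps 1, 2, 3, 4, 6, 7); step 5 is the one-step branch that supplies ring B from 8.

**Step 7 (key step, proposed new method).**
- What may go wrong: transmetalation of the electron-poor zinc reagent 16 and capture of the hindered secondary radical may be slow, so that hydrodebromination of 15 and homocoupling of 16 take over. During that time, proton transfer from the acidic C-4–H to the organozinc would erode the C-4 configuration or open a Favorskii-type loss of bromide. Catalyst control at C-2 may also be weaker than in the aryl series because the pyranone carbonyl can bind nickel.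
- Fallback (known chemistry, gives up catalytic control; sets out from 10 and 1, comes back at 17): Suzuki coupling of 10 with isopropenylboronic acid pinacol ester (PdCl2(dppf), K3PO4, aqueous dioxane) gives 3,5-dimethyl-2-pentyl-6-(prop-1-en-2-yl)-4H-pyran-4-one F1. Hydroboration with 9-BBN gives the B-alkyl borane F2, which NaBO3 oxidises to racemic 2-(1-hydroxypropan-2-yl)-3,5-dimethyl-6-pentyl-4H-pyran-4-one F3. Dess–Martin oxidation gives racemic 2-(3,5-dimethyl-4-oxo-6-pentyl-4H-pyran-2-yl)propanal F4. Separately, 1 and propanoic acid in polyphosphoric acid give 2,6-diethyl-3,5-dimethyl-4H-pyran-4-one F5, whose two lateral CH2 groups are equivalent. LiN(SiMe3)2 (THF, −78 °C) converts F5 into its lateral lithium dienolate F6, which adds to F4 to give 2-(6-ethyl-3,5-dimethyl-4-oxo-4H-pyran-2-yl)-4-(3,5-dimethyl-4-oxo-6-pentyl-4H-pyran-2-yl)pentan-3-ol F7 as a mixture of stereoisomers. Dess–Martin oxidation gives the ketone as its four stereoisomers F8. Preparative chromatography on a chiral stationary phase delivers 17. The other three isomers are re-equilibrated with a catalytic amine base and recycled; the lability that makes the target hard is what makes this recycling possible.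

**Step 6 (proposed new method).**
- What may go wrong: over-coupling at the second C–Br bond; reductive loss of bromine from 13 through a metal enolate that expels the second bromide (oxyallyl-type decomposition); and insufficient enantioselection with the pyranyl nucleophile.
- Fallback (known chemistry; sets out from 14, comes back at 15): Negishi coupling of 14 with methyl 2-bromoacrylate (Pd(PPh3)4, THF) gives methyl 2-(3,5-dimethyl-4-oxo-6-pentyl-4H-pyran-2-yl)prop-2-enoate F9. Saponification (LiOH, aqueous THF, 0 °C) gives 2-(3,5-dimethyl-4-oxo-6-pentyl-4H-pyran-2-yl)prop-2-enoic acid F10. Asymmetric hydrogenation with Ru(OAc)2[(S)-BINAP] (H2, methanol), the reaction type used for 2-arylpropanoic acids, gives (S)-2-(3,5-dimethyl-4-oxo-6-pentyl-4H-pyran-2-yl)propanoic acid F11 (the BINAP antipode is to be confirmed on this substrate). Oxalyl chloride (cat. DMF, CH2Cl2, 0 °C) gives (S)-2-(3,5-dimethyl-4-oxo-6-pentyl-4H-pyran-2-yl)propanoyl chloride F12. Diazoethane (ether, −20 °C) gives (4S)-2-diazo-4-(3,5-dimethyl-4-oxo-6-pentyl-4H-pyran-2-yl)pentan-3-one F13. Aqueous HBr in ether at 0 °C converts F13 into 15. No base is used after the hydrogenation, so the C-4 centre should be kept.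

**Step 4 (and its twin, step 5).**
- What may go wrong: statistical over-alkylation and a difficult separation of 8, the mono-alkyl product and the dialkyl product, because the two C–I bonds differ little in reactivity.
- Fallback (sets out from 6, comes back at 15 and 17): zincation of 6 as in step 3 gives 7, which is quenched with 1,2-dibromo-1,1,2,2-tetrachloroethane in place of iodine to give 2-bromo-6-iodo-3,5-dimethyl-4H-pyran-4-one F14. Negishi coupling with 9 or with 11 (PdCl2(dppf), 0 °C) then takes place at C–I before C–Br, with no statistics, and gives 2-bromo-3,5-dimethyl-6-pentyl-4H-pyran-4-one F15 and 2-bromo-6-ethyl-3,5-dimethyl-4H-pyran-4-one F16. Zinc insertion (Zn dust, LiCl, THF, 40 °C) gives (3,5-dimethyl-4-oxo-6-pentyl-4H-pyran-2-yl)zinc bromide F17 and (6-ethyl-3,5-dimethyl-4-oxo-4H-pyran-2-yl)zinc bromide F18, which take the place of 14 and 16 in steps 6 and 7.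

**Step 1.**
- What may go wrong: the second aminomethylenation may stall at the mono-enaminone, because a vinylogous amide deactivates the remaining α-CH2 group.
- Fallback (sets out from 1, comes back at 4): double Claisen condensation of 1 with diethyl oxalate (NaOEt, ethanol) gives diethyl 3,5-dimethyl-2,4,6-trioxoheptanedioate F19. Acid closes it to diethyl 3,5-dimethyl-4-oxo-4H-pyran-2,6-dicarboxylate F20. Hydrolysis (aq. HCl, reflux) gives 3,5-dimethyl-4-oxo-4H-pyran-2,6-dicarboxylic acid F21, and thermal decarboxylation (copper powder, about 200 °C) gives 4.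

## Further compounds

F1 | step 7 | 3,5-dimethyl-2-pentyl-6-(prop-1-en-2-yl)-4H-pyran-4-one | CCCCCc1oc(C(C)=C)c(C)c(=O)c1C
F2 | step 7 | 2-[1-(9-borabicyclo[3.3.1]nonan-9-yl)propan-2-yl]-3,5-dimethyl-6-pentyl-4H-pyran-4-one (racemic) | CCCCCc1oc(C(C)CB2C3CCCC2CCC3)c(C)c(=O)c1C
F3 | step 7 | 2-(1-hydroxypropan-2-yl)-3,5-dimethyl-6-pentyl-4H-pyran-4-one (racemic) | CCCCCc1oc(C(C)CO)c(C)c(=O)c1C
F4 | step 7 | 2-(3,5-dimethyl-4-oxo-6-pentyl-4H-pyran-2-yl)propanal (racemic) | CCCCCc1oc(C(C)C=O)c(C)c(=O)c1C
F5 | step 7 | 2,6-diethyl-3,5-dimethyl-4H-pyran-4-one | CCc1oc(CC)c(C)c(=O)c1C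
F6 | step 7 | lithium 6-ethyl-2-ethylidene-3,5-dimethyl-2H-pyran-4-olate | CC=C1OC(CC)=C(C)C(O[Li])=C1C
F7 | step 7 | 2-(6-ethyl-3,5-dimethyl-4-oxo-4H-pyran-2-yl)-4-(3,5-dimethyl-4-oxo-6-pentyl-4H-pyran-2-yl)pentan-3-ol (mixture of stereoisomers) | CCCCCc1oc(C(C)C(O)C(C)c2oc(CC)c(C)c(=O)c2C)c(C)c(=O)c1C
F8 | step 7 | 2-(6-ethyl-3,5-dimethyl-4-oxo-4H-pyran-2-yl)-4-(3,5-dimethyl-4-oxo-6-pentyl-4H-pyran-2-yl)pentan-3-one (mixture of the four stereoisomers) | CCCCCc1oc(C(C)C(=O)C(C)c2oc(CC)c(C)c(=O)c2C)c(C)c(=O)c1C
F9 | step 6 | methyl 2-(3,5-dimethyl-4-oxo-6-pentyl-4H-pyran-2-yl)prop-2-enoate | CCCCCc1oc(C(=C)C(=O)OC)c(C)c(=O)c1C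
F10 | step 6 | 2-(3,5-dimethyl-4-oxo-6-pentyl-4H-pyran-2-yl)prop-2-enoic acid | CCCCCc1oc(C(=C)C(=O)O)c(C)c(=O)c1C
F11 | step 6 | (S)-2-(3,5-dimethyl-4-oxo-6-pentyl-4H-pyran-2-yl)propanoic acid | CCCCCc1oc([C@H](C)C(=O)O)c(C)c(=O)c1C
F12 | step 6 | (S)-2-(3,5-dimethyl-4-oxo-6-pentyl-4H-pyran-2-yl)propanoyl chloride | CCCCCc1oc([C@H](C)C(=O)Cl)c(C)c(=O)c1C
F13 | step 6 | (4S)-2-diazo-4-(3,5-dimethyl-4-oxo-6-pentyl-4H-pyran-2-yl)pentan-3-one | CCCCCc1oc([C@H](C)C(=O)C(C)=[N+]=[N-])c(C)c(=O)c1C
F14 | step 4 | 2-bromo-6-iodo-3,5-dimethyl-4H-pyran-4-one | Cc1c(I)oc(Br)c(C)c1=O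
F15 | step 4 | 2-bromo-3,5-dimethyl-6-pentyl-4H-pyran-4-one | CCCCCc1oc(Br)c(C)c(=O)c1C
F16 | step 4 | 2-bromo-6-ethyl-3,5-dimethyl-4H-pyran-4-one | CCc1oc(Br)c(C)c(=O)c1C
F17 | step 4 | (3,5-dimethyl-4-oxo-6-pentyl-4H-pyran-2-yl)zinc bromide | CCCCCc1oc([Zn]Br)c(C)c(=O)c1C
F18 | step 4 | (6-ethyl-3,5-dimethyl-4-oxo-4H-pyran-2-yl)zinc bromide | CCc1oc([Zn]Br)c(C)c(=O)c1C
F19 | step 1 | diethyl 3,5-dimethyl-2,4,6-trioxoheptanedioate | CCOC(=O)C(=O)C(C)C(=O)C(C)C(=O)C(=O)OCC
F20 | step 1 | diethyl 3,5-dimethyl-4-oxo-4H-pyran-2,6-dicarboxylate | CCOC(=O)c1oc(C(=O)OCC)c(C)c(=O)c1C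
F21 | step 1 | 3,5-dimethyl-4-oxo-4H-pyran-2,6-dicarboxylic acid | Cc1c(C(=O)O)oc(C(=O)O)c(C)c1=O
A1 | alternative 1 | (2R,4R)-2-(6-ethyl-3,5-dimethyl-4-oxo-4H-pyran-2-yl)-4-(3,5-dimethyl-4-oxo-6-pentyl-4H-pyran-2-yl)pentan-3-ol (either C-3 epimer; same spatial arrangement at C-2 and C-4 as in 17, the descriptors change because the carbinol carbon ranks below the pyranone carbon) | CCCCCc1oc([C@H](C)C(O)[C@@H](C)c2oc(CC)c(C)c(=O)c2C)c(C)c(=O)c1C
A2 | alternative 2 | 2,6-diethyl-3,5-dimethyl-4H-pyran-4-one | CCc1oc(CC)c(C)c(=O)c1C
A3 | alternative 2 | (S)-2-(3,5-dimethyl-4-oxo-6-pentyl-4H-pyran-2-yl)propanal | CCCCCc1oc([C@H](C)C=O)c(C)c(=O)c1C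
A4 | alternative 3 | (S)-2-(3,5-dimethyl-4-oxo-6-pentyl-4H-pyran-2-yl)propanoyl chloride | CCCCCc1oc([C@H](C)C(=O)Cl)c(C)c(=O)c1C
A5 | alternative 3 | 2-(1-chloroethyl)-6-ethyl-3,5-dimethyl-4H-pyran-4-one (racemic) | CCc1oc(C(C)Cl)c(C)c(=O)c1C
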